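(The numbers in the tables are simulated with constants of no real substance; noise was put on by code.)

in all of them: electrophile 20 mM

|  | nucleophile | solid base | remark | time |
|---|---|---|---|---|
| autumn | 0.80 equiv | 0.50 equiv | run made earlier |  |
| spring | 2.1 equiv | 0.50 equiv | run made earlier |  |
| midnight | 3.9 equiv | 0.50 equiv | run made earlier |  |
| amber | 4.40 equiv | 0.500 equiv |  | 12 h |
| red | 1.10 equiv | 0.500 equiv |  | 12 h |
| violet | 2.20 equiv | 0.500 equiv |  | 12 h |

| run | time / h | electrophile / % | product / % |
|---|---|---|---|
| autumn | 1.50 | 57.4 | 27.4 |
| autumn | 3.00 | 45.8 | 36.0 |
| autumn | 5.00 | 39.0 | 42.8 |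
| autumn | 6.00 | 36.4 | 43.8 |
| autumn | 8.00 | 32.9 | 47.8 |
| spring | 0.833 | 38.8 | 41.0 |
| spring | 2.00 | 21.3 | 59.7 |
| spring | 4.00 | 12.4 | 73.4 |
| spring | 6.00 | 8.4 | 79.7 |
| spring | 8.00 | 6.5 | 84.2 |
| midnight | 0.667 | 25.3 | 53.9 |
| midnight | 1.33 | 13.2 | 70.7 |
| midnight | 2.50 | 6.9 | 83.4 |
| midnight | 4.00 | 3.4 | 91.1 |
| midnight | 8.00 | 1.0 | 97.9 |

(readings scatter by 0.3 percentage points)

* part of the electrophile that has reacted at the end, amber
* part of the electrophile that has reacted at the end, red
* part of the electrophile that has reacted at the end, violet
* what raising the equivalents of nucleophile from its lowest to its highest value here does to the part of the electrophile that has reacted (changes below 5 percentage points count as none) (it falls / no change / it rises)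

- at the start none of the solid base is in solution
- a reading or a percentage of product counts all its forms, free or not
- what has gone from electrophile into another species counts as reacted, even if it can come back
- a reading of electrophile is of its free form alone

**The order.** Over 12 h, watch c_nucleophile: I read the rate as first order in c_electrophile and in c_nucleophile, and c_nucleophile is the one that can fall away. Autumn shows it. Early on it made 0.183 h⁻¹ of the charge per hour, late 0.0200 h⁻¹, with 32.9% of the electrophile still free.

**The ceiling.** My reckoning takes two nucleophile per product, one to react and one to catch the acid. Autumn's last reading then overdraws its charge by 0.156 equiv, which I credit to dissolved solid base. Assuming steady dissolution, which the readings can't prove, that reaches 0.234 equiv by the end. So you get the product ceiling, half of the nucleophile charged plus base dissolved so far: for red, 66.7%.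

**Red's curve.** Red should average near 0.251 h⁻¹ over its first 1.50 h, scaling autumn by nucleophile. The knee comes near 55.0% product. After it, on my assumed dissolution, the ceiling itself rises at 0.00975 h⁻¹, and the curve climbs towards it. Violet's ceiling is 122% and amber's 232%, both above the charge, so there electrophile is the limiting reagent.

**The gap.** Reacted also counts electrophile held by product. Autumn's balance falls short by 19.3%, and that gap over free electrophile times unbound product reads 2.06. At the ceiling this holds 16.9% more, so I commit to 83.6% reacted in red.

**The forecast.** It gives 99.8% for amber, 81% for red, 96% for violet, and says it rises, on the ground that “each product costs nucleophile twice, once as reagent and once as acid scavenger”. Its red figure is lower than mine.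

**The flasks.** Amber gives >99.9%, red 82.5%, violet 96.7%: it rises, by 17 percentage points.

    electrophile + product ⇌ idle adduct, settled at all times (K = 110 M⁻¹)
    nucleophile + acid set free ⇌ protonated nucleophile, settled at all times (K = 3100 M⁻¹)
    solid base ⇌ free base, rate k3*(cs3 - [free base]) while solid is left; crystals form when [free base] > cs3 (solubility = 17.0 mM, k = 4.90 × 10⁻⁴ min⁻¹)
    crystals ⇌ product, rate k4*(cs4 - [product]) while solid is left; crystals form when [product] > cs4 (solubility = 14.0 mM, k = 0.0150 min⁻¹)
    acid set free + free base ⇌ salt of the base, settled at all times (K = 1.30 × 10⁵ M⁻¹)
    electrophile + nucleophile → acid set free + product (k = 0.410 M⁻¹ min⁻¹)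

**What happened.** Red stood at 64.6% product under its 66.7% ceiling after 12.0 h, with 12.8% of its nucleophile free, while its solid base kept dissolving, 40.2% left. The forecast's violet figure would fail if nucleophile fell towards 1.58 equiv, where violet's answer has moved 5 points. The neighbour, violet with 0.880 equiv of nucleophile, has a reckoned ceiling of 55.7% and stood at 55.9% product; the same holding reckons 74.8% reacted, and it gave 75.5%.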